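The δ-lactone is treated as CO2 inserted between its α-alkylidene carbon and its OCH2 carbon: the key step exploits the O–C(=O) unit of the six-membered ring. A trans-3,4-disubstituted γ-butyrolactone, a ring absent from the target, first fixes both ring-fusion stereocentres; its carbonyl carbon then becomes the side-chain alkyne and its OCH2 becomes CH2Cl. syn-Borylcupration gives a (Z)-alkenylboronate, and in the key step copper passes this carbon to CO2 while the new carboxylate displaces chloride, closing the lactone with E-alkylidene geometry in one operation. Ring-closing metathesis then forms the Z-cyclononene, and a hydroxyl-directed epoxidation completes the target.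

Key step: step 16

Assumption: (S)-(+)-linalool (7) is taken as enantiomerically pure commercial material; the two ring-fusion centres are set independently by the catalyst in step 3.

Step 1
Reactants: 1 2,3-dibromopropene; 2 vinylmagnesium bromide
Product: 3 2-bromopenta-1,4-diene
Conditions: CuI (5 mol %), THF, −10 °C → rt
Reagents that add atoms: none
Why: Copper-catalysed allylic substitution of the allylic bromide by the vinyl Grignard reagent should leave the vinylic C–Br bond untouched.

Step 2
Reactants: 3 2-bromopenta-1,4-diene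
Product: 4 4,4,5,5-tetramethyl-2-(penta-1,4-dien-2-yl)-1,3,2-dioxaborolane
Conditions: B2pin2, PdCl2(PPh3)2 (3 mol %), PPh3, KOPh, toluene, 50 °C
Reagents that add atoms: bis(pinacolato)diboron CC1(C)OB(OC1(C)C)B1OC(C)(C)C(C)(C)O1
Why: Miyaura borylation of a 1-alkenyl bromide with phenoxide as the mild base should give the alkenylboronate without touching the skipped diene.

Step 3
Reactants: 4 4,4,5,5-tetramethyl-2-(penta-1,4-dien-2-yl)-1,3,2-dioxaborolane; 5 2(5H)-furanone
Product: 6 (R)-4-(penta-1,4-dien-2-yl)dihydrofuran-2(3H)-one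
Conditions: [Rh(cod)OH]2 (2.5 mol %), (R)-BINAP (6 mol %), dioxane/H2O 10:1, 50 °C
Reagents that add atoms: none
Why: Hayashi–Miyaura rhodium-catalysed asymmetric conjugate addition should set the (R) centre, (R)-BINAP being the ligand enantiomer that delivers the alkenyl group to the face giving (R)-3-substituted cyclohexanones from cyclohexenone.

Step 4
Reactants: 7 (S)-(+)-linalool
Product: 8 (S)-triethyl[(3,7-dimethylocta-1,6-dien-3-yl)oxy]silane
Conditions: TESOTf, 2,6-lutidine, CH2Cl2, −78 → 0 °C
Reagents that add atoms: triethylsilyl trifluoromethanesulfonate CC[Si](CC)(CC)OS(=O)(=O)C(F)(F)F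
Why: Silylation with the silyl triflate should protect the hindered tertiary allylic alcohol under non-ionising conditions.

Step 5
Reactants: 8 (S)-triethyl[(3,7-dimethylocta-1,6-dien-3-yl)oxy]silane
Product: 10 (S)-4-methyl-4-(triethylsilyloxy)hex-5-enoic acid, via aldehyde 9 (not isolated)
Conditions: O3, CH2Cl2, −78 °C (Sudan Red 7B end point); Me2S; then NaClO2, NaH2PO4, 2-methyl-2-butene, t-BuOH/H2O, 0 °C → rt
Reagents that add atoms: ozone O=[O+][O-]; sodium chlorite [Na+].[O-]Cl=O
Why: Ozonolysis should cleave the electron-rich trisubstituted alkene far faster than the hindered monosubstituted vinyl group, and Pinnick oxidation then takes the aldehyde to the acid.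

Step 6
Reactants: 10 (S)-4-methyl-4-(triethylsilyloxy)hex-5-enoic acid
Product: 12 (S)-triethyl[(5-iodo-3-methylpent-1-en-3-yl)oxy]silane, via Barton ester 11 (not isolated)
Conditions: N-hydroxypyridine-2-thione, DCC, DMAP (cat.), CH2Cl2, 0 °C, dark; then CHI3, hν (tungsten lamp), rt
Reagents that add atoms: iodoform IC(I)I
Why: Barton decarboxylative iodination should turn the acid into the one-carbon-shorter primary iodide by a radical chain that is neutral and leaves the tertiary stereocentre alone.

Step 7
Reactants: 6 (R)-4-(penta-1,4-dien-2-yl)dihydrofuran-2(3H)-one; 12 (S)-triethyl[(5-iodo-3-methylpent-1-en-3-yl)oxy]silane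
Product: 14 (3S,4R)-3-[(S)-3-methyl-3-(triethylsilyloxy)pent-4-en-1-yl]-4-(penta-1,4-dien-2-yl)dihydrofuran-2(3H)-one, via lithium enolate 13 (not isolated)
Conditions: LDA, THF, −78 °C; then 12, DMPU, −78 → −20 °C
Reagents that add atoms: none
Why: Alkylation of the lactone enolate should occur anti to the C4 substituent and so set the trans (3S,4R) relationship of the future ring-fusion carbons.

Step 8
Reactants: 14 (3S,4R)-3-[(S)-3-methyl-3-(triethylsilyloxy)pent-4-en-1-yl]-4-(penta-1,4-dien-2-yl)dihydrofuran-2(3H)-one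
Product: 15 (3S,4R)-3-[(S)-3-methyl-3-(triethylsilyloxy)pent-4-en-1-yl]-4-(penta-1,4-dien-2-yl)tetrahydrofuran-2-ol (anomeric mixture)
Conditions: DIBAL-H (1.1 equiv), CH2Cl2, −78 °C; Rochelle salt
Reagents that add atoms: none
Why: Partial reduction with DIBAL-H at low temperature should stop at the lactol because the aluminium hemiacetal is stable until work-up.

Step 9
Reactants: 15 (3S,4R)-3-[(S)-3-methyl-3-(triethylsilyloxy)pent-4-en-1-yl]-4-(penta-1,4-dien-2-yl)tetrahydrofuran-2-ol
Product: 16 (2R,3S,6S)-3-ethynyl-6-methyl-2-(penta-1,4-dien-2-yl)-6-(triethylsilyloxy)oct-7-en-1-ol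
Conditions: dimethyl (1-diazo-2-oxopropyl)phosphonate, K2CO3, MeOH, 0 °C → rt
Reagents that add atoms: dimethyl (1-diazo-2-oxopropyl)phosphonate COP(=O)(OC)C(=[N+]=[N-])C(C)=O
Why: Seyferth–Gilbert homologation with the Ohira–Bestmann reagent on the open hydroxy-aldehyde form should turn the former lactone carbonyl carbon into the alkyne carbon and free the primary alcohol, the mild base sparing the α-stereocentre.

Step 10
Reactants: 16 (2R,3S,6S)-3-ethynyl-6-methyl-2-(penta-1,4-dien-2-yl)-6-(triethylsilyloxy)oct-7-en-1-ol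
Product: 17 (2R,3S,6S)-1-chloro-3-ethynyl-6-methyl-2-(penta-1,4-dien-2-yl)-6-(triethylsilyloxy)oct-7-ene
Conditions: PPh3, NCS, THF, 0 °C → rt
Reagents that add atoms: N-chlorosuccinimide O=C1CCC(=O)N1Cl
Why: Appel-type chlorination should convert the primary alcohol by SN2 into a chloride that tolerates the acetylide, borylcopper and alkoxide chemistry ahead.

Step 11
Reactants: 18 3-methylbut-2-en-1-ol (prenol)
Product: 19 (S)-(3,3-dimethyloxiran-2-yl)methanol
Conditions: Ti(OiPr)4 (cat.), L-(+)-DIPT, t-BuOOH, 4 Å MS, CH2Cl2, −20 °C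
Reagents that add atoms: tert-butyl hydroperoxide CC(C)(C)OO
Why: Sharpless asymmetric epoxidation with the L-(+)-tartrate should deliver oxygen to the alkene face that gives the (S) epoxide.

Step 12
Reactants: 19 (S)-(3,3-dimethyloxiran-2-yl)methanol
Product: 20 (R)-3,3-dimethyloxirane-2-carbaldehyde
Conditions: TEMPO (cat.), PhI(OAc)2, CH2Cl2, rt; used as a solution
Reagents that add atoms: none
Why: Oxoammonium (TEMPO) oxidation should give the sensitive epoxy aldehyde without epimerisation or epoxide opening.

Step 13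
Reactants: 17 (2R,3S,6S)-1-chloro-3-ethynyl-6-methyl-2-(penta-1,4-dien-2-yl)-6-(triethylsilyloxy)oct-7-ene; 20 (R)-3,3-dimethyloxirane-2-carbaldehyde
Product: 22 (S)-propargylic alcohol, 17 extended at the alkyne terminus by an (S)-CH(OH) unit carrying the (S)-3,3-dimethyloxiran-2-yl group, via lithium acetylide 21 (not isolated)
Conditions: n-BuLi, THF, −78 °C; then 20, −78 °C; NH4Cl
Reagents that add atoms: none
Why: Acetylide addition under Felkin–Anh control, with the epoxide C–O bond antiperiplanar to the incoming nucleophile and the cis-methyl group reinforcing the bias, should give the anti epoxy alcohol with the (S) carbinol.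

Step 14
Reactants: 22 (S)-propargylic alcohol
Product: 23 triethylsilyl ether of 22 (bis-silyl ether)
Conditions: TESCl, imidazole, DMAP (cat.), CH2Cl2, 0 °C
Reagents that add atoms: triethylsilyl chloride CC[Si](Cl)(CC)CC
Why: Silylation should mask the epoxy alcohol so that base and CO2 in step 16 cannot trigger Payne rearrangement or carbonate formation.

Step 15
Reactants: 23 bis-silyl ether
Product: 24 (Z)-alkenyl pinacolboronate, boron on the alkene carbon attached to the chain stereocentre and cis to the new vinylic hydrogen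
Conditions: B2pin2, CuCl (10 mol %), PCy3 (12 mol %), NaOt-Bu (15 mol %), MeOH (2 equiv), toluene, rt
Reagents that add atoms: bis(pinacolato)diboron CC1(C)OB(OC1(C)C)B1OC(C)(C)C(C)(C)O1
Why: Copper-catalysed formal hydroboration (syn borylcupration, then protonation by methanol) should place boron on the alkyne carbon remote from the propargylic oxygen and hydrogen cis to it, the unactivated alkenes and the chloride remaining spectators.

Step 16
Reactants: 24 (Z)-alkenyl pinacolboronate
Product: 26 (3E,4S,5R)-3-{(2S)-2-[(2S)-3,3-dimethyloxiran-2-yl]-2-(triethylsilyloxy)ethylidene}-4-[(3S)-3-methyl-3-(triethylsilyloxy)pent-4-en-1-yl]-5-(penta-1,4-dien-2-yl)tetrahydro-2H-pyran-2-one, via potassium carboxylate 25 (not isolated)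
Conditions: (IPr)CuCl (10 mol %), KOt-Bu (1.1 equiv), CO2 (1 atm), THF, 65 °C; then DMF, NaI (cat.), 65 °C
Reagents that add atoms: carbon dioxide O=C=O
Why: tert-Butoxide adds to the pinacolboronate, the alkenyl group passes to (IPr)Cu with retention, CO2 inserts into the Cu–C bond and the copper carboxylate is released as potassium carboxylate 25, which then displaces the primary chloride. The closest known reactions are the copper–NHC-catalysed carboxylation of alkenylboronic esters with CO2 and the in situ O-alkylation of the resulting carboxylates by alkyl halides. The only ring closed is the δ-lactone, by 6-exo-tet SN2 attack of carboxylate oxygen on CH2Cl. No stereocentre is created; the E geometry of the alkylidene (carbonyl trans to the silyloxy-bearing carbon) is carried over from the (Z)-alkenylboronate because transmetalation and insertion keep the alkene configuration, and both future ring-fusion centres are untouched. The step needs carboxylation to outrun protodemetalation and base attack on the chloride: the boronate ties up the alkoxide as its ate complex, the chloride is inert to copper and borate until the carboxylate exists, C-alkylation would require a four-membered ring, and the silyl ethers keep the epoxy alcohol away from CO2 and base.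

Step 17
Reactants: 26 δ-lactone triene
Product: 27 trans-fused (Z)-cyclononene δ-lactone, bis-triethylsilyl ether
Conditions: Grubbs II (15 mol %), toluene (0.5 mM), 80 °C
Reagents that add atoms: none
Why: Ring-closing metathesis should load ruthenium on the allyl terminus and close onto the vinyl group, the nine-membered ring forcing the Z alkene, while the trisubstituted alkylidene lactone and the 1,1-disubstituted alkene stay out.

Step 18
Reactants: 27 bis-triethylsilyl ether
Product: 28 diol (free tertiary allylic and secondary alcohols)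
Conditions: TBAF, AcOH, THF, 0 °C → rt
Reagents that add atoms: none
Why: Buffered fluoride desilylation should free both alcohols without Payne rearrangement of the epoxy alcohol or lactone opening.

Step 19
Reactants: 28 diol
Product: 29 CNP0147265.1
Conditions: VO(acac)2 (10 mol %), t-BuOOH, CH2Cl2, 0 °C
Reagents that add atoms: tert-butyl hydroperoxide CC(C)(C)OO
Why: Vanadium-catalysed hydroxyl-directed epoxidation should deliver oxygen to the Z-cyclononene face syn to the tertiary allylic hydroxyl (the cis-epoxy alcohol typical of medium-ring Z-cycloalkenols), setting both epoxide centres and sparing the electron-poor alkylidene lactone and the undirected methylene.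

Compound list
1 | 2,3-dibromopropene | C=C(Br)CBr | starting material
2 | vinylmagnesium bromide | C=C[Mg]Br | starting material
3 | 2-bromopenta-1,4-diene | C=CCC(Br)=C | intermediate
4 | 4,4,5,5-tetramethyl-2-(penta-1,4-dien-2-yl)-1,3,2-dioxaborolane | C=CCC(=C)B1OC(C)(C)C(C)(C)O1 | intermediate
5 | 2(5H)-furanone | O=C1OCC=C1 | starting material
6 | (R)-4-(penta-1,4-dien-2-yl)dihydrofuran-2(3H)-one | C=CCC(=C)[C@@H]1COC(=O)C1 | intermediate
7 | (S)-(+)-linalool | C=C[C@@](C)(O)CCC=C(C)C | starting material
8 | (S)-triethyl[(3,7-dimethylocta-1,6-dien-3-yl)oxy]silane | C=C[C@@](C)(O[Si](CC)(CC)CC)CCC=C(C)C | intermediate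
9 | (S)-4-methyl-4-(triethylsilyloxy)hex-5-enal | C=C[C@@](C)(O[Si](CC)(CC)CC)CCC=O | intermediate
10 | (S)-4-methyl-4-(triethylsilyloxy)hex-5-enoic acid | C=C[C@@](C)(O[Si](CC)(CC)CC)CCC(=O)O | intermediate
11 | 2-thioxopyridin-1(2H)-yl (S)-4-methyl-4-(triethylsilyloxy)hex-5-enoate (Barton ester) | C=C[C@@](C)(O[Si](CC)(CC)CC)CCC(=O)On1ccccc1=S | intermediate
12 | (S)-triethyl[(5-iodo-3-methylpent-1-en-3-yl)oxy]silane | C=C[C@@](C)(O[Si](CC)(CC)CC)CCI | intermediate
13 | lithium enolate of 6 | C=CCC(=C)[C@@H]1COC([O-])=C1.[Li+] | intermediate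
14 | (3S,4R)-3-[(S)-3-methyl-3-(triethylsilyloxy)pent-4-en-1-yl]-4-(penta-1,4-dien-2-yl)dihydrofuran-2(3H)-one | C=CCC(=C)[C@@H]1COC(=O)[C@H]1CC[C@](C)(O[Si](CC)(CC)CC)C=C | intermediate
15 | (3S,4R)-3-[(S)-3-methyl-3-(triethylsilyloxy)pent-4-en-1-yl]-4-(penta-1,4-dien-2-yl)tetrahydrofuran-2-ol | C=CCC(=C)[C@@H]1COC(O)[C@H]1CC[C@](C)(O[Si](CC)(CC)CC)C=C | intermediate
16 | (2R,3S,6S)-3-ethynyl-6-methyl-2-(penta-1,4-dien-2-yl)-6-(triethylsilyloxy)oct-7-en-1-ol | C=CCC(=C)[C@H](CO)[C@@H](C#C)CC[C@](C)(O[Si](CC)(CC)CC)C=C | intermediate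
17 | (2R,3S,6S)-1-chloro-3-ethynyl-6-methyl-2-(penta-1,4-dien-2-yl)-6-(triethylsilyloxy)oct-7-ene | C=CCC(=C)[C@H](CCl)[C@@H](C#C)CC[C@](C)(O[Si](CC)(CC)CC)C=C | intermediate
18 | 3-methylbut-2-en-1-ol (prenol) | CC(C)=CCO | starting material
19 | (S)-(3,3-dimethyloxiran-2-yl)methanol | OC[C@@H]1OC1(C)C | intermediate
20 | (R)-3,3-dimethyloxirane-2-carbaldehyde | O=C[C@@H]1OC1(C)C | intermediate
21 | lithium acetylide of 17 | C=CCC(=C)[C@H](CCl)[C@@H](C#[C-])CC[C@](C)(O[Si](CC)(CC)CC)C=C.[Li+] | intermediate
22 | (S)-propargylic alcohol (anti epoxy alcohol) | C=CCC(=C)[C@H](CCl)[C@@H](C#C[C@H](O)[C@@H]1OC1(C)C)CC[C@](C)(O[Si](CC)(CC)CC)C=C | intermediate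
23 | triethylsilyl ether of 22 | C=CCC(=C)[C@H](CCl)[C@@H](C#C[C@H](O[Si](CC)(CC)CC)[C@@H]1OC1(C)C)CC[C@](C)(O[Si](CC)(CC)CC)C=C | intermediate
24 | (Z)-alkenyl pinacolboronate | C=CCC(=C)[C@H](CCl)[C@@H](/C(=C\[C@H](O[Si](CC)(CC)CC)[C@@H]1OC1(C)C)B1OC(C)(C)C(C)(C)O1)CC[C@](C)(O[Si](CC)(CC)CC)C=C | intermediate
25 | potassium (E)-alkenyl carboxylate | C=CCC(=C)[C@H](CCl)[C@@H](/C(=C\[C@H](O[Si](CC)(CC)CC)[C@@H]1OC1(C)C)C(=O)[O-])CC[C@](C)(O[Si](CC)(CC)CC)C=C.[K+] | intermediate
26 | (3E,4S,5R)-α-alkylidene δ-lactone triene, bis-triethylsilyl ether | C=CCC(=C)[C@@H]1COC(=O)/C(=C/[C@H](O[Si](CC)(CC)CC)[C@@H]2OC2(C)C)[C@H]1CC[C@](C)(O[Si](CC)(CC)CC)C=C | intermediate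
27 | trans-fused (Z)-cyclononene δ-lactone, bis-triethylsilyl ether | C=C1C/C=C\[C@@](C)(O[Si](CC)(CC)CC)CC[C@@H]2/C(=C\[C@H](O[Si](CC)(CC)CC)[C@@H]3OC3(C)C)C(=O)OC[C@@H]12 | intermediate
28 | trans-fused (Z)-cyclononene δ-lactone diol | C=C1C/C=C\[C@@](C)(O)CC[C@@H]2/C(=C\[C@H](O)[C@@H]3OC3(C)C)C(=O)OC[C@@H]12 | intermediate
29 | CNP0147265.1 | C=C1C[C@H]2O[C@H]2[C@@](C)(O)CC[C@@H]2/C(=C\[C@H](O)[C@@H]3OC3(C)C)C(=O)OC[C@@H]12 | target

Total step count: 19. Longest linear sequence: 14 steps (steps 1, 2, 3, 7, 8, 9, 10, 13, 14, 15, 16, 17, 18, 19; the branch from linalool through steps 4 to 6 is equally long).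

Steps most likely to fail

Step 16. Boron-to-copper transfer at the hindered, α-branched alkenyl carbon may be slow, so that protonation of the alkenylcopper (loss of boron without CO2 uptake) or base-induced loss of HCl overtakes carboxylation. The fallback sets out from 24 and returns at 26. Iododeboronation with retention (NaOMe, then I2, THF/MeOH, 0 °C) would give the (E)-alkenyl iodide F1. Iodine–lithium exchange (t-BuLi, Et2O, −78 °C) and a CO2 quench would give the lithium carboxylate F2. Warming F2 in DMF with NaI would close the lactone by the same O-alkylation and give 26.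

Step 17. The carbene loaded on the allyl terminus may fail to engage the vinyl group shielded by the quaternary silyloxy carbon, so that intermolecular metathesis to dimers and oligomers takes over. The fallback sets out from 26 and returns at 28. Both silyl ethers would be removed first (TBAF, AcOH, THF) to give the triene diol F3. Ring closure of F3 (Hoveyda–Grubbs II, toluene, high dilution, 80 °C), now assisted by the free tertiary allylic hydroxyl at a much less hindered vinyl carbinol, would give 28 directly.

Step 15. Boron may be delivered to the wrong alkyne carbon, since both termini are branched and only the inductive effect of the propargylic oxygen separates them, or the alkenylcopper may lose the β-silyloxy group. The fallback sets out from 22 and returns at 24. Dess–Martin oxidation would give the ynone F4. Copper-catalysed conjugate borylation (CuCl, Xantphos, NaOt-Bu, B2pin2, MeOH, THF) would place boron at the β-carbon by conjugation and give the (Z)-β-boryl enone F5. Luche reduction would give the anti epoxy alcohol F6, and silylation (TESCl, imidazole) would return to 24.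

Further compounds
F1 | step 16 | (E)-alkenyl iodide from iododeboronation of 24 | C=CCC(=C)[C@H](CCl)[C@@H](/C(I)=C\[C@H](O[Si](CC)(CC)CC)[C@@H]1OC1(C)C)CC[C@](C)(O[Si](CC)(CC)CC)C=C
F2 | step 16 | lithium (E)-alkenyl carboxylate | C=CCC(=C)[C@H](CCl)[C@@H](/C(=C\[C@H](O[Si](CC)(CC)CC)[C@@H]1OC1(C)C)C(=O)[O-])CC[C@](C)(O[Si](CC)(CC)CC)C=C.[Li+]
F3 | step 17 | δ-lactone triene diol (desilylated 26) | C=CCC(=C)[C@@H]1COC(=O)/C(=C/[C@H](O)[C@@H]2OC2(C)C)[C@H]1CC[C@](C)(O)C=C
F4 | step 15 | epoxy ynone from oxidation of 22 | C=CCC(=C)[C@H](CCl)[C@@H](C#CC(=O)[C@@H]1OC1(C)C)CC[C@](C)(O[Si](CC)(CC)CC)C=C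
F5 | step 15 | (Z)-β-boryl enone | C=CCC(=C)[C@H](CCl)[C@@H](/C(=C\C(=O)[C@@H]1OC1(C)C)B1OC(C)(C)C(C)(C)O1)CC[C@](C)(O[Si](CC)(CC)CC)C=C
F6 | step 15 | (Z)-boryl allylic alcohol, (S) carbinol | C=CCC(=C)[C@H](CCl)[C@@H](/C(=C\[C@H](O)[C@@H]1OC1(C)C)B1OC(C)(C)C(C)(C)O1)CC[C@](C)(O[Si](CC)(CC)CC)C=C
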